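## Retrosynthetic overview

1. Key bond: C5–C6 of the target ring. It is traced back to a photochemical [1,3]-sigmatropic shift of the CMe2 carbon in (1R,5R)-(+)-verbenone 1, which gives chrysanthenone 2 and closes the carbocycle that becomes the cyclohexene.
2. C1–O bond: Baeyer–Villiger oxygen insertion into the cyclobutanone of 2 at the bridgehead remote from the alkene. The alkene is masked as an epoxide (3, 4) and restored (via 5) to give bridged lactone 6.
3. Lactone 6 is reduced to cis-diol 7; the CH2–OAr bond comes from 7 and umbelliferone 8 (Mitsunobu), giving 9.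
4. (R)-2-Methylbutanoic acid 10 is joined last: ester C–O disconnection of target 11 into 9 and 10.
5. Ring order: the cyclohexene is the only ring made (in 1 → 2, then freed from the cyclobutanone and lactone bridges); the coumarin rings are bought in 8.

Assumption: 1 and 10 are bought as single enantiomers (≥98% ee, checked by chiral GC); both are catalogue compounds.

The regiochemistry of the Baeyer–Villiger step and the enantiomeric fidelity of the photochemical step are argued from mechanism, not from a known procedure on these exact substrates.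

## Route

Step 1
Reactants: 1 (1R,5R)-(+)-verbenone
Product: 2 (1S,5R)-chrysanthenone
Conditions: hν (350–365 nm, Pyrex), degassed cyclohexane (0.03 M), 20 °C, to ca. 75% conversion
Reagents that add atoms: none
Why: Photochemical [1,3]-sigmatropic alkyl shift of the enone, in which the CMe2 carbon stays bonded to bridgehead C1 and moves from C5 to the α-carbon C3 on the only face it can reach, so the new C–C bond and the new stereocentre (C5 of the target) are dictated by the bridgehead bought in 1, while long-wavelength light and incomplete conversion limit the photoreversible ketene pathway of 2 that would erode ee.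

Step 2
Reactants: 2 (1S,5R)-chrysanthenone
Product: 4 (1R,2R,3S,5R)-2,3-epoxy-2,8,8-trimethyl-6-oxabicyclo[3.2.1]octan-7-one, via epoxy ketone 3 (not isolated)
Conditions: DMDO (1.2 equiv), acetone, 0 °C; evaporate; mCPBA (1.5 equiv), NaHCO3 (buffer), CH2Cl2, 0 °C → rt
Reagents that add atoms: dimethyldioxirane CC1(C)OO1; mCPBA OOC(=O)c1cccc(Cl)c1
Why: Dioxirane epoxidation takes the alkene face under the small carbonyl bridge (anti to the CMe2 bridge) and leaves the ketone alone, and in the Baeyer–Villiger oxidation of the strained cyclobutanone the bridgehead that now bears the electron-withdrawing oxirane (no longer allylic) is the poorer migrating group, so the remote bridgehead shifts to oxygen with retention and becomes the carbinol stereocentre (C1 of the target).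

Step 3
Reactants: 4 (1R,2R,3S,5R)-2,3-epoxy-2,8,8-trimethyl-6-oxabicyclo[3.2.1]octan-7-one
Product: 6 (1S,5R)-2,8,8-trimethyl-6-oxabicyclo[3.2.1]oct-2-en-7-one, via iodohydrin 5 (not isolated)
Conditions: Zn dust, NaI, NaOAc, AcOH, 0 °C → rt
Reagents that add atoms: none
Why: Cornforth-type deoxygenation, in which iodide opens the oxirane anti at the less hindered secondary carbon and zinc removes iodide and hydroxyl by reductive anti-elimination, restores the ring alkene without touching the lactone or its two stereocentres.

Step 4
Reactants: 6 (1S,5R)-2,8,8-trimethyl-6-oxabicyclo[3.2.1]oct-2-en-7-one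
Product: 7 (1R,5S)-5-(hydroxymethyl)-4,6,6-trimethylcyclohex-3-en-1-ol
Conditions: LiAlH4, THF, 0 °C → rt; Fieser work-up
Reagents that add atoms: none
Why: Hydride reduction of the lactone breaks no bond at either stereocentre, so the cis diol is obtained with both configurations intact.

Step 5
Reactants: 7 (1R,5S)-5-(hydroxymethyl)-4,6,6-trimethylcyclohex-3-en-1-ol; 8 umbelliferone (7-hydroxy-2H-chromen-2-one)
Product: 9 7-{[(1S,5R)-5-hydroxy-2,6,6-trimethylcyclohex-2-en-1-yl]methoxy}-2H-chromen-2-one
Conditions: PPh3, DIAD, THF, 0 °C → rt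
Reagents that add atoms: none
Why: Mitsunobu etherification, in which the primary carbinol is activated as its alkoxyphosphonium ion and displaced by the acidic phenol (pKa about 8) whereas the neopentylic secondary hydroxyl next to the CMe2 carbon is too hindered to be activated, touches no stereocentre.

Step 6
Reactants: 9 7-{[(1S,5R)-5-hydroxy-2,6,6-trimethylcyclohex-2-en-1-yl]methoxy}-2H-chromen-2-one; 10 (R)-2-methylbutanoic acid
Product: 11 (1R,5S)-4,6,6-trimethyl-5-{[(2-oxo-2H-chromen-7-yl)oxy]methyl}cyclohex-3-en-1-yl (2R)-2-methylbutanoate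
Conditions: DCC, DMAP (0.5 equiv), CH2Cl2, rt, 24–48 h
Reagents that add atoms: none
Why: Steglich esterification via the acyl-DMAP cation acylates the hindered secondary alcohol with retention (its C–O bond is not broken), and the mild carbodiimide conditions do not enolise the bought α-stereocentre of the acid.

## Compound list

1 | (1R,5R)-(+)-verbenone, (1R,5R)-4,6,6-trimethylbicyclo[3.1.1]hept-3-en-2-one | CC1=CC(=O)[C@@H]2C[C@H]1C2(C)C | starting material
2 | (1S,5R)-chrysanthenone, (1S,5R)-2,7,7-trimethylbicyclo[3.1.1]hept-2-en-6-one | CC1=CC[C@H]2C(=O)[C@@H]1C2(C)C | intermediate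
3 | epoxy ketone, (1R,2R,3S,5R)-2,3-epoxy-2,7,7-trimethylbicyclo[3.1.1]heptan-6-one, oxirane oxygen on the face of the carbonyl bridge | C[C@]12O[C@H]1C[C@H]3C(=O)[C@@H]2C3(C)C | intermediate
4 | epoxy lactone, (1R,2R,3S,5R)-2,3-epoxy-2,8,8-trimethyl-6-oxabicyclo[3.2.1]octan-7-one, oxirane oxygen on the face of the lactone bridge | C[C@]12O[C@H]1C[C@H]3OC(=O)[C@@H]2C3(C)C | intermediate
5 | iodohydrin, 2-hydroxy-3-iodo-2,8,8-trimethyl-6-oxabicyclo[3.2.1]octan-7-one, tertiary OH on the face of the lactone bridge and iodide at C3 on the opposite face | C[C@]1(O)[C@H](I)C[C@H]2OC(=O)[C@@H]1C2(C)C | intermediate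
6 | (1S,5R)-2,8,8-trimethyl-6-oxabicyclo[3.2.1]oct-2-en-7-one | CC1=CC[C@H]2OC(=O)[C@@H]1C2(C)C | intermediate
7 | (1R,5S)-5-(hydroxymethyl)-4,6,6-trimethylcyclohex-3-en-1-ol | O[C@@H]1CC=C(C)[C@H](CO)C1(C)C | intermediate
8 | umbelliferone, 7-hydroxy-2H-chromen-2-one | Oc1ccc2ccc(=O)oc2c1 | starting material
9 | 7-{[(1S,5R)-5-hydroxy-2,6,6-trimethylcyclohex-2-en-1-yl]methoxy}-2H-chromen-2-one | O[C@@H]1CC=C(C)[C@H](COc2ccc3ccc(=O)oc3c2)C1(C)C | intermediate
10 | (R)-2-methylbutanoic acid | CC[C@@H](C)C(=O)O | starting material
11 | (1R,5S)-4,6,6-trimethyl-5-{[(2-oxo-2H-chromen-7-yl)oxy]methyl}cyclohex-3-en-1-yl (2R)-2-methylbutanoate | CC[C@@H](C)C(=O)O[C@@H]1CC=C(C)[C@H](COc2ccc3ccc(=O)oc3c2)C1(C)C | target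

## Step count and risks

Total steps: 6. Longest linear sequence: 6 (1 → 2 → 4 → 6 → 7 → 9 → 11).

Steps most likely to fail:

Step 1. Chrysanthenone 2 is itself photolabile: it opens reversibly to an achiral dienylketene that recloses to racemic 2, so yield is moderate and ee can erode. Any ring enantiomer that leaks through would end as a diastereomer of 11. Fallback: do not rely on the light step for optical purity. Carry the scalemic material to diol 7 and convert it with 4-nitrobenzoyl chloride, pyridine and DMAP into the crystalline bis(4-nitrobenzoate) F1. Recrystallise F1 to constant rotation and cleave it with K2CO3 in MeOH. This loop sets out from 7 and comes back to the route at 7.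

Step 2. Both bridgeheads of the cyclobutanone are tertiary, so the oxirane may not bias the Baeyer–Villiger migration enough, and epoxy ketone 3 is acid-labile like pinene oxide. Fallback: switch off the allylic bridgehead with a diol instead of an oxirane. From 2, OsO4 (cat.) with NMO gives the cis-diol ketone F2, attack again coming under the carbonyl bridge. Buffered mCPBA then gives the diol lactone F3, where a β-hydroxyl sits on the unwanted migrating carbon and no oxirane can rearrange. Thiocarbonyldiimidazole gives the cyclic thionocarbonate F4, and P(OMe)3 at 110 °C (Corey–Winter) restores the alkene. This sets out from 2 and comes back at 6.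

Step 5. The primary carbinol is β-branched and slow in SN2, and the free cis secondary hydroxyl can close onto the activated carbon to give a bridged bicyclic ether. Fallback: take the secondary hydroxyl out of play before the ether is made. From 7, TBSCl and imidazole silylate only the primary alcohol to give the primary silyl ether F5. DCC and DMAP with acid 10 give the silyl ether ester F6, and HF·pyridine frees the hydroxy ester F7. Mitsunobu coupling of F7 with 8 then gives the target directly. This sets out from 7 and comes back at 11.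

## Further compounds

F1 | step 1 | (1R,5S)-4,6,6-trimethyl-5-{[(4-nitrobenzoyl)oxy]methyl}cyclohex-3-en-1-yl 4-nitrobenzoate | O=C(c1ccc(cc1)[N+](=O)[O-])O[C@@H]1CC=C(C)[C@H](COC(=O)c2ccc(cc2)[N+](=O)[O-])C1(C)C
F2 | step 2 | cis-2,3-dihydroxy-2,7,7-trimethylbicyclo[3.1.1]heptan-6-one, both OH on the face of the carbonyl bridge | C[C@]1(O)[C@@H](O)C[C@H]2C(=O)[C@@H]1C2(C)C
F3 | step 2 | cis-2,3-dihydroxy-2,8,8-trimethyl-6-oxabicyclo[3.2.1]octan-7-one, both OH on the face of the lactone bridge | C[C@]1(O)[C@@H](O)C[C@H]2OC(=O)[C@@H]1C2(C)C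
F4 | step 2 | 2,3-cyclic thionocarbonate of F3 | C[C@]12OC(=S)O[C@H]1C[C@H]3OC(=O)[C@@H]2C3(C)C
F5 | step 5 | (1R,5S)-5-{[(tert-butyldimethylsilyl)oxy]methyl}-4,6,6-trimethylcyclohex-3-en-1-ol | O[C@@H]1CC=C(C)[C@H](CO[Si](C)(C)C(C)(C)C)C1(C)C
F6 | step 5 | (1R,5S)-5-{[(tert-butyldimethylsilyl)oxy]methyl}-4,6,6-trimethylcyclohex-3-en-1-yl (2R)-2-methylbutanoate | CC[C@@H](C)C(=O)O[C@@H]1CC=C(C)[C@H](CO[Si](C)(C)C(C)(C)C)C1(C)C
F7 | step 5 | (1R,5S)-5-(hydroxymethyl)-4,6,6-trimethylcyclohex-3-en-1-yl (2R)-2-methylbutanoate | CC[C@@H](C)C(=O)O[C@@H]1CC=C(C)[C@H](CO)C1(C)C
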